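**Retrosynthetic overview**
- Last operations: equilibration of the labile centres, after ring-closing metathesis and hydrogenation close the 18-membered macrocycle in the five-carbon bridge between C-9 and C-1′.
- Rings C and D (1-oxaquinolizidine): condensation of an anti-1,3-amino alcohol with a racemic 5-chloro-2-alkyl aldehyde (N,O-acetal formation, then N-alkylation).
- Ring B (ketone ring): 6-endo aza-Michael addition of the ring A N–H to an isopropenyl ketone. Ring A comes from an N-Boc δ-lactam (lactamol olefination/aza-Michael), and C-9′ from Ir-catalysed asymmetric hydrogenation of an alkylidene lactam.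
- C-2/C-3: ketoreductase-catalysed dynamic kinetic reduction of an α-methyl-β-keto ester built from oct-7-enoic acid and ethyl propanoate.
- Ring order: A, then B, then C, then D, then the macrocycle.

**Assumptions and notation**
- Assumption: the five epimerisable centres (C-9, C-9a, C-1′, C-3′, C-9a′) have their thermodynamically preferred configuration in the target, so they are set by equilibration; until the step that sets them they are carried as epimer mixtures and written without descriptors.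
- Assumption: the ketoreductase variant and the ligand antipode are the ones that panel screening shows to give the stated configurations.
- Locants: oxaquinolizidine O-1, C-2, C-3, C-4, N-5, C-6 to C-9, C-9a; quinolizidinone C-1′, C-2′ (C=O), C-3′, C-4′, N-5′, C-6′ to C-9′, C-9a′. Target: 2R,3S,9R,9aS,1′R,3′R,9′S,9a′S.
- Ox = (5S,6R)-3-(tert-butoxycarbonyl)-2,2,5-trimethyl-1,3-oxazinan-6-yl.

**Route**

Step 1
Reactants: 1 oct-7-enoic acid; 2 ethyl propanoate
Product: 4 ethyl 2-methyl-3-oxodec-9-enoate (racemic), via acyl imidazolide 3 (not isolated)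
Conditions: 1, CDI, THF, rt; added to 2 (2.2 equiv)/LiN(i-Pr)2 (2.2 equiv), THF, −78 to −20 °C; 1 M HCl
Reagents that add atoms: none
Why: Crossed Claisen condensation; the acyl imidazolide acylates the ester enolate and the second enolate equivalent deprotonates the product, which stops over-acylation.

Step 2
Reactants: 4 ethyl 2-methyl-3-oxodec-9-enoate
Product: 5 ethyl (2R,3R)-3-hydroxy-2-methyldec-9-enoate
Conditions: ketoreductase (KRED, anti- and 3R-selective variant), NADP+ (cat.), i-PrOH (15 vol%), phosphate buffer pH 7.5, DMSO (5 vol%), 30 °C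
Reagents that add atoms: none
Why: Enzymatic dynamic reductive kinetic resolution; C-2 racemises through the enol in the buffer while the enzyme reduces only one enantiomer from one face, setting both centres (anti, 2R,3R).

Step 3
Reactants: 5 ethyl (2R,3R)-3-hydroxy-2-methyldec-9-enoate
Product: 6 (2R,3R)-3-hydroxy-2-methyldec-9-enamide
Conditions: NH3 (7 M in MeOH), 50 °C, sealed vessel
Reagents that add atoms: ammonia N
Why: Ester aminolysis assisted by the β-hydroxyl; ammonia is too weak a base to epimerise C-2.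

Step 4
Reactants: 6 (2R,3R)-3-hydroxy-2-methyldec-9-enamide
Product: 7 (2S,3R)-1-amino-2-methyldec-9-en-3-ol
Conditions: LiAlH4, THF, reflux; H2O/NaOH work-up
Reagents that add atoms: none
Why: Hydride reduction of the primary amide to the amine; no stereocentre is touched (the C-2 descriptor changes only through CIP priorities).

Step 5
Reactants: 7 (2S,3R)-1-amino-2-methyldec-9-en-3-ol
Product: 8 tert-butyl N-[(2S,3R)-3-hydroxy-2-methyldec-9-en-1-yl]carbamate
Conditions: Boc2O, Et3N, CH2Cl2, 0 °C to rt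
Reagents that add atoms: di-tert-butyl dicarbonate CC(C)(C)OC(=O)OC(=O)OC(C)(C)C
Why: Chemoselective N-acylation (carbamate formation) of the amine over the secondary alcohol.

Step 6
Reactants: 8 tert-butyl N-[(2S,3R)-3-hydroxy-2-methyldec-9-en-1-yl]carbamate
Product: 9 tert-butyl (5S,6R)-6-(hept-6-en-1-yl)-2,2,5-trimethyl-1,3-oxazinane-3-carboxylate
Conditions: 2,2-dimethoxypropane, BF3·OEt2 (cat.), acetone, rt
Reagents that add atoms: 2,2-dimethoxypropane COC(C)(C)OC
Why: Acid-catalysed transacetalisation to the six-membered N,O-acetonide, which removes both acidic protons for the base steps that follow.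

Step 7
Reactants: 9 tert-butyl (5S,6R)-6-(hept-6-en-1-yl)-2,2,5-trimethyl-1,3-oxazinane-3-carboxylate
Product: 11 tert-butyl (5S,6R)-2,2,5-trimethyl-6-(6-oxohexyl)-1,3-oxazinane-3-carboxylate, via ozonide 10 (not isolated)
Conditions: O3, CH2Cl2, −78 °C; PPh3, −78 °C to rt
Reagents that add atoms: ozone [O-][O+]=O
Why: Ozonolysis of the terminal alkene with reductive work-up; carbamate and acetonide are inert.

Step 8
Reactants: 11 tert-butyl (5S,6R)-2,2,5-trimethyl-6-(6-oxohexyl)-1,3-oxazinane-3-carboxylate; 12 tert-butyl 2-oxopiperidine-1-carboxylate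
Product: 13 tert-butyl 3-[1-hydroxy-6-(Ox)hexyl]-2-oxopiperidine-1-carboxylate (diastereomer mixture)
Conditions: 12, LiN(SiMe3)2, THF, −78 °C; then 11, −78 °C; AcOH quench at −78 °C
Reagents that add atoms: none
Why: Lithium enolate aldol addition of the N-Boc lactam; the cold quench prevents N-to-O Boc transfer, and the new centres are removed in the next step.

Step 9
Reactants: 13 tert-butyl 3-[1-hydroxy-6-(Ox)hexyl]-2-oxopiperidine-1-carboxylate
Product: 15 tert-butyl (3E)-3-[6-(Ox)hexylidene]-2-oxopiperidine-1-carboxylate, via mesylate 14 (not isolated)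
Conditions: MsCl, Et3N, CH2Cl2, 0 °C; then DBU, rt
Reagents that add atoms: none
Why: Mesylation followed by E1cB elimination gives the thermodynamically preferred E-alkylidene lactam.

Step 10
Reactants: 15 tert-butyl (3E)-3-[6-(Ox)hexylidene]-2-oxopiperidine-1-carboxylate
Product: 16 tert-butyl (3S)-3-[6-(Ox)hexyl]-2-oxopiperidine-1-carboxylate
Conditions: H2 (50 bar), [Ir(cod)(SpinPHOX)]BArF (2 mol%; chiral spiro phosphine–oxazoline, ArF = 3,5-(CF3)2C6H3), CH2Cl2, rt
Reagents that add atoms: none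
Why: Catalyst-controlled asymmetric hydrogenation of the exocyclic α,β-unsaturated lactam sets C-3 (the future C-9′) as S, independent of the remote oxazinane centres.

Step 11
Reactants: 16 tert-butyl (3S)-3-[6-(Ox)hexyl]-2-oxopiperidine-1-carboxylate
Product: 17 tert-butyl (3S)-2-hydroxy-3-[6-(Ox)hexyl]piperidine-1-carboxylate (anomer mixture)
Conditions: LiEt3BH, THF, −78 °C; H2O
Reagents that add atoms: none
Why: Partial hydride reduction of the imide-like N-Boc lactam carbonyl stops at the hemiaminal; the oxazinane carbamate is not reduced at −78 °C.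

Step 12
Reactants: 17 tert-butyl (3S)-2-hydroxy-3-[6-(Ox)hexyl]piperidine-1-carboxylate
Product: 19 ethyl 2-{(3S)-1-(tert-butoxycarbonyl)-3-[6-(Ox)hexyl]piperidin-2-yl}acetate (C-2 epimers), via open-chain enoate 18 (not isolated)
Conditions: (EtO)2P(O)CH2CO2Et, NaH, THF, 0 °C to rt
Reagents that add atoms: triethyl phosphonoacetate CCOC(=O)CP(=O)(OCC)OCC
Why: Horner–Wadsworth–Emmons olefination of the ring-opened aldehyde tautomer followed by 6-exo-trig aza-Michael addition of the carbamate anion; the C-2 (future C-9a′) configuration is corrected in step 16.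

Step 13
Reactants: 19 ethyl 2-{(3S)-1-(tert-butoxycarbonyl)-3-[6-(Ox)hexyl]piperidin-2-yl}acetate
Product: 20 ethyl 2-{(3S)-1-(tert-butoxycarbonyl)-3-[6-(Ox)hexyl]piperidin-2-yl}pent-4-enoate (epimer mixture)
Conditions: LiN(SiMe3)2, THF/DMPU, −78 °C; allyl bromide, −78 °C
Reagents that add atoms: allyl bromide C=CCBr
Why: Ester enolate alkylation with a reactive allylic halide at the only enolisable position; the new centre (future C-1′) is set later by equilibration.

Step 14
Reactants: 20 ethyl 2-{(3S)-1-(tert-butoxycarbonyl)-3-[6-(Ox)hexyl]piperidin-2-yl}pent-4-enoate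
Product: 21 N-methoxy-N-methyl-2-{(3S)-1-(tert-butoxycarbonyl)-3-[6-(Ox)hexyl]piperidin-2-yl}pent-4-enamide
Conditions: MeNH(OMe)·HCl, i-PrMgCl, THF, −20 to 0 °C
Reagents that add atoms: N,O-dimethylhydroxylamine hydrochloride CNOC.Cl
Why: Weinreb amide formation by aminolysis of the ester with the magnesium amide, without Lewis acids that would open the acetonide.

Step 15
Reactants: 21 N-methoxy-N-methyl-2-{(3S)-1-(tert-butoxycarbonyl)-3-[6-(Ox)hexyl]piperidin-2-yl}pent-4-enamide
Product: 22 tert-butyl (3S)-2-(2-methyl-3-oxohepta-1,6-dien-4-yl)-3-[6-(Ox)hexyl]piperidine-1-carboxylate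
Conditions: isopropenylmagnesium bromide, THF, 0 °C; cold 0.5 M HCl
Reagents that add atoms: isopropenylmagnesium bromide CC(=C)[Mg]Br
Why: Weinreb ketone synthesis; the chelated tetrahedral intermediate prevents a second addition and releases the isopropenyl ketone only on work-up.

Step 16
Reactants: 22 tert-butyl (3S)-2-(2-methyl-3-oxohepta-1,6-dien-4-yl)-3-[6-(Ox)hexyl]piperidine-1-carboxylate
Product: 24 (1R,3R,9S,9aS)-9-[(7R,8S)-9-amino-7-hydroxy-8-methylnonyl]-3-methyl-1-(prop-2-en-1-yl)octahydro-2H-quinolizin-2-one, via amino enone bis-trifluoroacetate 23 (not isolated)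
Conditions: CF3CO2H/CH2Cl2/H2O (10:10:1), 0 °C to rt; evaporate; K2CO3, MeOH (5 mM), rt to 45 °C
Reagents that add atoms: none
Why: Acidolysis of both Boc groups and the acetonide, then 6-endo-trig aza-Michael closure of ring B; base equilibrates C-9a′ (retro-aza-Michael at the N–H stage) and C-1′/C-3′ (enolisation) to the trans-fused ring with equatorial C-9′ and C-3′ groups and an axial C-1′ allyl, while C-9′ is never adjacent to an iminium.

Step 17
Reactants: 25 hex-5-enenitrile; 26 1-bromo-3-chloropropane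
Product: 27 2-(3-chloropropyl)hex-5-enenitrile (racemic)
Conditions: LiN(i-Pr)2, THF, −78 °C; then 26, −78 °C to rt
Reagents that add atoms: none
Why: Nitrile α-alkylation by SN2 displacement of bromide in preference to chloride.

Step 18
Reactants: 27 2-(3-chloropropyl)hex-5-enenitrile
Product: 28 2-(3-chloropropyl)hex-5-enal (racemic)
Conditions: i-Bu2AlH, CH2Cl2, −78 °C; then 1 M HCl, 0 °C
Reagents that add atoms: water O
Why: Partial reduction of the nitrile to the aldimine and hydrolysis; the α-centre needs no control because it epimerises in steps 19 to 22.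

Step 19
Reactants: 24 (1R,3R,9S,9aS)-9-[(7R,8S)-9-amino-7-hydroxy-8-methylnonyl]-3-methyl-1-(prop-2-en-1-yl)octahydro-2H-quinolizin-2-one; 28 2-(3-chloropropyl)hex-5-enal
Product: 30 (1R,3R,9S,9aS)-9-{6-[(2R,3S)-9-(but-3-en-1-yl)-3-methyloctahydro-2H-pyrido[2,1-b][1,3]oxazin-2-yl]hexyl}-3-methyl-1-(prop-2-en-1-yl)octahydro-2H-quinolizin-2-one (C-9/C-9a epimers), via tetrahydro-1,3-oxazine 29 (not isolated)
Conditions: 4 Å MS, CH2Cl2, rt; then i-Pr2NEt, NaI (cat.), MeCN, 70 °C
Reagents that add atoms: none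
Why: The amino alcohol and the aldehyde condense to the cyclic N,O-acetal (ring C), whose N–H then closes ring D by 6-exo-tet N-alkylation; C-9 and C-9a are labile and converge later.

Step 20
Reactants: 30 oxaquinolizidine–quinolizidinone diene
Product: 31 macrocyclic alkene (target skeleton with a C=C in the C-9 to C-1′ bridge; E/Z and C-9/C-9a mixtures)
Conditions: TsOH (2.2 equiv), CH2Cl2 (1 mM), second-generation Grubbs catalyst [RuCl2(=CHPh)(H2IMes)(PCy3)] (10 mol%), 40 °C; Et3N quench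
Reagents that add atoms: none
Why: Ring-closing metathesis of two terminal alkenes forms the 18-membered ring; full protonation keeps both nitrogens off ruthenium and, with no free lone pair, the β-amino ketone cannot undergo retro-Mannich cleavage.

Step 21
Reactants: 31 macrocyclic alkene
Product: 32 saturated macrocycle (epimer mixture at the labile centres)
Conditions: H2 (1 atm), Pd/C, EtOAc/MeOH, rt
Reagents that add atoms: none
Why: Heterogeneous hydrogenation of the disubstituted alkene; ketone and N,O-acetal are untouched under neutral conditions.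

Step 22
Reactants: 32 saturated macrocycle
Product: 33 target CNP0236330.1 (2R,3S,9R,9aS,1′R,3′R,9′S,9a′S)
Conditions: AcOH (3 equiv), MeOH, rt, 12 h; then K2CO3 (6 equiv), MeOH, 45 °C, 24 h
Reagents that add atoms: none
Why: Thermodynamic equilibration; weak acid opens the N,O-acetal reversibly (iminium/enamine) so C-9/C-9a settle trans-fused and all-equatorial, and base re-converges C-1′/C-3′ by enolisation, both anchored to the fixed C-2, C-3 and C-9′ centres.

**Compound list**
1 | oct-7-enoic acid | C=CCCCCCC(=O)O | starting material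
2 | ethyl propanoate | CCOC(=O)CC | starting material
3 | 1-(oct-7-enoyl)imidazole | C=CCCCCCC(=O)n1ccnc1 | intermediate
4 | ethyl 2-methyl-3-oxodec-9-enoate (racemic) | CCOC(=O)C(C)C(=O)CCCCCC=C | intermediate
5 | ethyl (2R,3R)-3-hydroxy-2-methyldec-9-enoate | CCOC(=O)[C@H](C)[C@H](O)CCCCCC=C | intermediate
6 | (2R,3R)-3-hydroxy-2-methyldec-9-enamide | NC(=O)[C@H](C)[C@H](O)CCCCCC=C | intermediate
7 | (2S,3R)-1-amino-2-methyldec-9-en-3-ol | NC[C@H](C)[C@H](O)CCCCCC=C | intermediate
8 | tert-butyl N-[(2S,3R)-3-hydroxy-2-methyldec-9-en-1-yl]carbamate | CC(C)(C)OC(=O)NC[C@H](C)[C@H](O)CCCCCC=C | intermediate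
9 | tert-butyl (5S,6R)-6-(hept-6-en-1-yl)-2,2,5-trimethyl-1,3-oxazinane-3-carboxylate | CC(C)(C)OC(=O)N1C[C@H](C)[C@@H](CCCCCC=C)OC1(C)C | intermediate
10 | tert-butyl (5S,6R)-2,2,5-trimethyl-6-[5-(1,2,4-trioxolan-3-yl)pentyl]-1,3-oxazinane-3-carboxylate (ozonide) | CC(C)(C)OC(=O)N1C[C@H](C)[C@@H](CCCCCC2OCOO2)OC1(C)C | intermediate
11 | tert-butyl (5S,6R)-2,2,5-trimethyl-6-(6-oxohexyl)-1,3-oxazinane-3-carboxylate | CC(C)(C)OC(=O)N1C[C@H](C)[C@@H](CCCCCC=O)OC1(C)C | intermediate
12 | tert-butyl 2-oxopiperidine-1-carboxylate | O=C1CCCCN1C(=O)OC(C)(C)C | starting material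
13 | tert-butyl 3-[1-hydroxy-6-(Ox)hexyl]-2-oxopiperidine-1-carboxylate | CC(C)(C)OC(=O)N1C[C@H](C)[C@@H](CCCCCC(O)C2CCCN(C(=O)OC(C)(C)C)C2=O)OC1(C)C | intermediate
14 | methanesulfonate of 13 | CC(C)(C)OC(=O)N1C[C@H](C)[C@@H](CCCCCC(OS(C)(=O)=O)C2CCCN(C(=O)OC(C)(C)C)C2=O)OC1(C)C | intermediate
15 | tert-butyl (3E)-3-[6-(Ox)hexylidene]-2-oxopiperidine-1-carboxylate | CC(C)(C)OC(=O)N1C[C@H](C)[C@@H](CCCCC/C=C2\CCCN(C(=O)OC(C)(C)C)C2=O)OC1(C)C | intermediate
16 | tert-butyl (3S)-3-[6-(Ox)hexyl]-2-oxopiperidine-1-carboxylate | CC(C)(C)OC(=O)N1C[C@H](C)[C@@H](CCCCCC[C@H]2CCCN(C(=O)OC(C)(C)C)C2=O)OC1(C)C | intermediate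
17 | tert-butyl (3S)-2-hydroxy-3-[6-(Ox)hexyl]piperidine-1-carboxylate | CC(C)(C)OC(=O)N1C[C@H](C)[C@@H](CCCCCC[C@H]2CCCN(C(=O)OC(C)(C)C)C2O)OC1(C)C | intermediate
18 | ethyl (2E,4S)-4-[3-(tert-butoxycarbonylamino)propyl]-10-(Ox)dec-2-enoate | CC(C)(C)OC(=O)N1C[C@H](C)[C@@H](CCCCCC[C@@H](CCCNC(=O)OC(C)(C)C)/C=C/C(=O)OCC)OC1(C)C | intermediate
19 | ethyl 2-{(3S)-1-(tert-butoxycarbonyl)-3-[6-(Ox)hexyl]piperidin-2-yl}acetate | CC(C)(C)OC(=O)N1C[C@H](C)[C@@H](CCCCCC[C@H]2CCCN(C(=O)OC(C)(C)C)C2CC(=O)OCC)OC1(C)C | intermediate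
20 | ethyl 2-{(3S)-1-(tert-butoxycarbonyl)-3-[6-(Ox)hexyl]piperidin-2-yl}pent-4-enoate | CC(C)(C)OC(=O)N1C[C@H](C)[C@@H](CCCCCC[C@H]2CCCN(C(=O)OC(C)(C)C)C2C(CC=C)C(=O)OCC)OC1(C)C | intermediate
21 | N-methoxy-N-methyl-2-{(3S)-1-(tert-butoxycarbonyl)-3-[6-(Ox)hexyl]piperidin-2-yl}pent-4-enamide | CC(C)(C)OC(=O)N1C[C@H](C)[C@@H](CCCCCC[C@H]2CCCN(C(=O)OC(C)(C)C)C2C(CC=C)C(=O)N(C)OC)OC1(C)C | intermediate
22 | tert-butyl (3S)-2-(2-methyl-3-oxohepta-1,6-dien-4-yl)-3-[6-(Ox)hexyl]piperidine-1-carboxylate | CC(C)(C)OC(=O)N1C[C@H](C)[C@@H](CCCCCC[C@H]2CCCN(C(=O)OC(C)(C)C)C2C(CC=C)C(=O)C(C)=C)OC1(C)C | intermediate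
23 | 4-{(3S)-3-[(7R,8S)-9-amino-7-hydroxy-8-methylnonyl]piperidin-2-yl}-2-methylhepta-1,6-dien-3-one bis(trifluoroacetate) | NC[C@H](C)[C@H](O)CCCCCC[C@H]1CCCNC1C(CC=C)C(=O)C(C)=C.OC(=O)C(F)(F)F.OC(=O)C(F)(F)F | intermediate
24 | (1R,3R,9S,9aS)-9-[(7R,8S)-9-amino-7-hydroxy-8-methylnonyl]-3-methyl-1-(prop-2-en-1-yl)octahydro-2H-quinolizin-2-one | C[C@@H]1CN2CCC[C@H](CCCCCC[C@@H](O)[C@@H](C)CN)[C@H]2[C@@H](CC=C)C1=O | intermediate
25 | hex-5-enenitrile | C=CCCCC#N | starting material
26 | 1-bromo-3-chloropropane | ClCCCBr | starting material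
27 | 2-(3-chloropropyl)hex-5-enenitrile (racemic) | C=CCCC(CCCCl)C#N | intermediate
28 | 2-(3-chloropropyl)hex-5-enal (racemic) | C=CCCC(CCCCl)C=O | intermediate
29 | (1R,3R,9S,9aS)-9-{6-[(5S,6R)-2-(1-chlorooct-7-en-4-yl)-5-methyl-1,3-oxazinan-6-yl]hexyl}-3-methyl-1-(prop-2-en-1-yl)octahydro-2H-quinolizin-2-one | C[C@@H]1CN2CCC[C@H](CCCCCC[C@H]3OC(NC[C@@H]3C)C(CCC=C)CCCCl)[C@H]2[C@@H](CC=C)C1=O | intermediate
30 | (1R,3R,9S,9aS)-9-{6-[(2R,3S)-9-(but-3-en-1-yl)-3-methyloctahydro-2H-pyrido[2,1-b][1,3]oxazin-2-yl]hexyl}-3-methyl-1-(prop-2-en-1-yl)octahydro-2H-quinolizin-2-one | C[C@@H]1CN2CCC[C@H](CCCCCC[C@H]3OC4C(CCC=C)CCCN4C[C@@H]3C)[C@H]2[C@@H](CC=C)C1=O | intermediate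
31 | macrocyclic alkene (target skeleton with C=C in the C-9 to C-1′ bridge; C-9/C-9a and E/Z unassigned) | C[C@@H]1CN2CCC[C@@H]3CCCCCC[C@H]4OC5C(CCC=CC[C@@H](C1=O)[C@H]32)CCCN5C[C@@H]4C | intermediate
32 | saturated macrocycle (C-9/C-9a unassigned) | C[C@@H]1CN2CCC[C@@H]3CCCCCC[C@H]4OC5C(CCCCC[C@@H](C1=O)[C@H]32)CCCN5C[C@@H]4C | intermediate
33 | CNP0236330.1 (2R,3S,9R,9aS,1′R,3′R,9′S,9a′S) | C[C@@H]1CN2CCC[C@@H]3CCCCCC[C@H]4O[C@H]5[C@H](CCCCC[C@@H](C1=O)[C@H]32)CCCN5C[C@@H]4C | target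

**Totals and risks**
Total step count: 22. Longest linear sequence: 20 (steps 1 to 16 and 19 to 22); steps 17 and 18 form a two-step side branch.

The three steps most likely to fail:

Step 10 (enantioselective hydrogenation of a heavily functionalised alkylidene lactam). The fallback sets out from 15 and comes back at 16. LiOH in THF/H2O at 0 °C opens the activated N-Boc lactam to (E)-2-[3-(tert-butoxycarbonylamino)propyl]-8-(Ox)oct-2-enoic acid F1. Carboxylate-directed hydrogenation with Ru(OAc)2[(R)-H8-BINAP] (or its antipode, whichever gives 2S), H2 (50 bar), MeOH then gives (2S)-2-[3-(tert-butoxycarbonylamino)propyl]-8-(Ox)octanoic acid F2. EDC·HCl/DMAP in CH2Cl2 re-closes the N-Boc lactam by acylation of the carbamate nitrogen to give 16.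

Step 20 (metathesis macrocyclisation of a bis-amine carrying an N,O-acetal). The fallback sets out from 21 and comes back at 32; the macrocycle is closed by N,O-acetal formation instead of metathesis.
- Aldehyde 28 is converted (HC(OMe)3, MeOH, cat. TsOH) into 5-(3-chloropropyl)-6,6-dimethoxyhex-1-ene F3.
- Cross-metathesis of 21 with excess F3 under [RuCl2(=CHPh)(H2IMes)(PCy3)], with no basic nitrogen present, gives the chain-extended unsaturated Weinreb amide F4.
- H2, Pd/C gives the saturated chloro-acetal Weinreb amide F5.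
- Isopropenylmagnesium bromide gives the chloro-acetal isopropenyl ketone F6.
- CF3CO2H/H2O unmasks both amines, the alcohol and the aldehyde together. Neutralisation at 1 mM (i-Pr2NEt, NaI, MeCN, 60 °C) closes ring B by aza-Michael addition and the macrocycle by oxazine formation and N-alkylation, giving 32.

Step 22 (convergence of five labile centres inside the macrocycle). The fallback sets out from 30 and comes back at 33; the quinolizidinone centres set in the open-chain series (step 16) are frozen instead of re-equilibrated.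
- NaBH4 in MeOH at 0 °C reduces 30 to the open-chain quinolizidin-2-ol diene F7, in which C-1′, C-3′ and C-9a′ can no longer epimerise.
- Metathesis as the bis-tosylate salt gives the macrocyclic quinolizidin-2-ol alkene F8.
- H2, Pd/C and then AcOH/MeOH (only the N,O-acetal can still equilibrate) give the saturated macrocyclic quinolizidin-2-ol F9.
- Swern oxidation ((COCl)2, DMSO, Et3N, −78 °C) returns the ketone without touching the set centres and gives 33.

**Further compounds**
F1 | step 10 | (E)-2-[3-(tert-butoxycarbonylamino)propyl]-8-(Ox)oct-2-enoic acid | CC(C)(C)OC(=O)N1C[C@H](C)[C@@H](CCCCC/C=C(\CCCNC(=O)OC(C)(C)C)C(=O)O)OC1(C)C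
F2 | step 10 | (2S)-2-[3-(tert-butoxycarbonylamino)propyl]-8-(Ox)octanoic acid | CC(C)(C)OC(=O)N1C[C@H](C)[C@@H](CCCCCC[C@@H](CCCNC(=O)OC(C)(C)C)C(=O)O)OC1(C)C
F3 | step 20 | 5-(3-chloropropyl)-6,6-dimethoxyhex-1-ene | C=CCCC(CCCCl)C(OC)OC
F4 | step 20 | chain-extended unsaturated Weinreb amide (cross-metathesis product of 21 and F3) | CC(C)(C)OC(=O)N1C[C@H](C)[C@@H](CCCCCC[C@H]2CCCN(C(=O)OC(C)(C)C)C2C(CC=CCCC(CCCCl)C(OC)OC)C(=O)N(C)OC)OC1(C)C
F5 | step 20 | saturated chloro-acetal Weinreb amide | CC(C)(C)OC(=O)N1C[C@H](C)[C@@H](CCCCCC[C@H]2CCCN(C(=O)OC(C)(C)C)C2C(CCCCCC(CCCCl)C(OC)OC)C(=O)N(C)OC)OC1(C)C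
F6 | step 20 | chloro-acetal isopropenyl ketone | CC(C)(C)OC(=O)N1C[C@H](C)[C@@H](CCCCCC[C@H]2CCCN(C(=O)OC(C)(C)C)C2C(CCCCCC(CCCCl)C(OC)OC)C(=O)C(C)=C)OC1(C)C
F7 | step 22 | open-chain quinolizidin-2-ol diene (carbinol of 30) | C[C@@H]1CN2CCC[C@H](CCCCCC[C@H]3OC4C(CCC=C)CCCN4C[C@@H]3C)[C@H]2[C@@H](CC=C)C1O
F8 | step 22 | macrocyclic quinolizidin-2-ol alkene | C[C@@H]1CN2CCC[C@@H]3CCCCCC[C@H]4OC5C(CCC=CC[C@@H](C1O)[C@H]32)CCCN5C[C@@H]4C
F9 | step 22 | saturated macrocyclic quinolizidin-2-ol | C[C@@H]1CN2CCC[C@@H]3CCCCCC[C@H]4O[C@H]5[C@H](CCCCC[C@@H](C1O)[C@H]32)CCCN5C[C@@H]4C
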